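**Retrosynthetic overview**
1. Target 13 comes from its bis-pivalate 12 by ester methanolysis, and 12 from the 3-silyl oxolane 10 by Fleming–Tamao oxidation with retention, so the C3 hydroxyl is carried as a C3–SiMe2Ph group.
2. The oxolane, the only ring that is built (both arene rings come from vanillin), is closed in one operation from the (R,Z)-allylsilane 7 and the aldehyde 2, forming the C4–C5 bond and the O1–C2 bond.
3. Enabling feature: the tertiary carbinol carbon C3 sits between the methyl-bearing C4 and the benzylic C2 (ring B). A silyl group that starts on C2 and shifts to C3 makes C4 nucleophilic, then C2 cationic, and finally becomes the C3–OH.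
4. Silane 7 comes from the racemic α-chlorobenzylsilane 5 and (Z)-2-bromobut-2-ene 6 by an enantioconvergent nickel-catalysed reductive coupling; 5 and 2 both derive from vanillin 1.
5. The one stereocentre and the Z geometry of 7 are relayed into all four stereocentres of the ring in step 5.

Key step: step 5

Remark: (Z)-2-bromobut-2-ene is taken as purchasable as the single geometric isomer, and the ligand antipode in step 4 is whichever one delivers (R)-7, to be fixed in a pilot run.

**Step 1**
Reactants: 1 vanillin (4-hydroxy-3-methoxybenzaldehyde)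
Product: 2 4-formyl-2-methoxyphenyl pivalate
Conditions: PivCl, Et3N, DMAP (cat.), CH2Cl2, 0 °C to rt
Reagents that add atoms: pivaloyl chloride, CC(C)(C)C(Cl)=O
Why: DMAP-catalysed O-acylation of the phenol; the electron-poor, hindered aryl ester should survive the copper, nickel and BF3 steps and damp ionisation of the later benzylic C–O bonds.

**Step 2**
Reactants: 2 4-formyl-2-methoxyphenyl pivalate
Product: 3 rac-4-{hydroxy[dimethyl(phenyl)silyl]methyl}-2-methoxyphenyl pivalate
Conditions: PhMe2Si–Bpin, (IPr)CuCl (5 mol %; IPr = 1,3-bis(2,6-diisopropylphenyl)imidazol-2-ylidene), NaOtBu (5 mol %), MeOH (2 equiv), THF, 0 °C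
Reagents that add atoms: dimethyl(phenyl)silylboronic acid pinacol ester, CC1(C)OB(OC1(C)C)[Si](C)(C)c1ccccc1
Why: copper-catalysed 1,2-addition of nucleophilic silicon to an aldehyde (Si–B transmetalation to a copper silyl, carbonyl insertion, protonolysis by MeOH), mild enough to avoid Brook rearrangement and ester cleavage; the racemic centre is acceptable because step 4 is stereoconvergent.

**Step 3**
Reactants: 3 rac-4-{hydroxy[dimethyl(phenyl)silyl]methyl}-2-methoxyphenyl pivalate
Product: 5 rac-4-{chloro[dimethyl(phenyl)silyl]methyl}-2-methoxyphenyl pivalate, via chlorosulfite ester 4 (not isolated)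
Conditions: SOCl2, pyridine, CH2Cl2, 0 °C
Reagents that add atoms: thionyl chloride, O=S(Cl)Cl
Why: dehydroxychlorination of a benzylic alcohol through its chlorosulfite with chloride displacement; pyridine buffers HCl so the benzylic C–Si bond is not protonolysed.

**Step 4**
Reactants: 5 rac-4-{chloro[dimethyl(phenyl)silyl]methyl}-2-methoxyphenyl pivalate; 6 (Z)-2-bromobut-2-ene (methyl groups trans)
Product: 7 4-{(1R,2Z)-1-[dimethyl(phenyl)silyl]-2-methylbut-2-en-1-yl}-2-methoxyphenyl pivalate
Conditions: NiCl2(dme) (10 mol %), indane-fused bis(oxazoline) ligand with cyclopropane-1,1-diyl bridge (11 mol %), cobalt phthalocyanine Co(C32H16N8) (5 mol %), Mn powder (3 equiv), NMP, 5 °C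
Reagents that add atoms: none
Why: nickel-catalysed asymmetric reductive cross-electrophile coupling of an α-chlorobenzylsilane with an alkenyl bromide; the planar α-silyl benzylic radical from either enantiomer of 5 is captured by the chiral alkenylnickel species and reductive elimination sets C1 under ligand control, while the Z geometry of 6 is carried over because the steps at the sp2 carbon are stereoretentive.

**Step 5**
Reactants: 7 4-{(1R,2Z)-1-[dimethyl(phenyl)silyl]-2-methylbut-2-en-1-yl}-2-methoxyphenyl pivalate; 2 4-formyl-2-methoxyphenyl pivalate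
Product: 10 (2R,3S,4S,5S)-3-[dimethyl(phenyl)silyl]-3,4-dimethyl-2,5-bis(3-methoxy-4-pivaloyloxyphenyl)oxolane, via beta-silyl tertiary cation 8 (not isolated), via benzylic cation 9 (not isolated)
Conditions: BF3·OEt2 (2.5 equiv), CH2Cl2, 4 Å MS, −78 °C; Et3N then NaHCO3 quench at −78 °C
Reagents that add atoms: none
Why: Silyl-migration [3+2] annulation of an allylsilane with an aldehyde (the ring-forming variant of the Hosomi–Sakurai reaction): the γ-carbon of 7 adds anti to silicon to BF3-bound 2 (C4–C5 bond) to give tertiary β-silyl cation 8, a suprafacial 1,2-silyl shift gives the silicon-bridged benzylic cation 9, and the alkoxide oxygen closes on it anti to silicon (O1–C2 bond). The closest known reaction type is the BF3-promoted annulation of enantioenriched crotylsilanes with aryl aldehydes to 3-silyl tetrahydrofurans. The oxolane closes by capture of the benzylic cation by oxygen, formally a 5-endo opening of the siliranium ion at its benzylic carbon, which is allowed because that carbon is cationic (ring B). Stereocontrol: the Z γ-methyl forces the C1–H of 7 into the alkene plane (A1,3 strain) so one alkene face is attacked anti to silicon (C4); the Z geometry with the suprafacial shift places silicon cis and the C3 methyl trans to the C4 methyl (C3); backside closure places ring B trans to silicon (C2); and an open antiperiplanar transition state with ring A gauche to the γ-hydrogen (syn topicity) places ring A cis to the C4 methyl (C5). The step needs annulation to win over desilylative allylation, which the benzylic stabilisation of the migration terminus, the low temperature and the non-nucleophilic BF3-alkoxide should secure, while the pivalates keep both benzylic C–O bonds from re-ionising so that the kinetic product persists.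

**Step 6**
Reactants: 10 (2R,3S,4S,5S)-3-[dimethyl(phenyl)silyl]-3,4-dimethyl-2,5-bis(3-methoxy-4-pivaloyloxyphenyl)oxolane
Product: 12 (2R,3S,4S,5S)-3,4-dimethyl-2,5-bis(3-methoxy-4-pivaloyloxyphenyl)oxolan-3-ol, via fluorosilane 11 (not isolated)
Conditions: HBF4·OEt2, CH2Cl2, 0 °C; then mCPBA, KF, DMF, rt
Reagents that add atoms: 3-chloroperbenzoic acid, OOC(=O)c1cccc(Cl)c1
Why: Fleming–Tamao oxidation; ipso-protodesilylation removes the phenyl group to give fluorosilane 11, and peracid with fluoride then drives 1,2-migration of the tertiary carbon from silicon to oxygen with retention, so C3–Si becomes C3–OH without change of configuration.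

**Step 7**
Reactants: 12 (2R,3S,4S,5S)-3,4-dimethyl-2,5-bis(3-methoxy-4-pivaloyloxyphenyl)oxolan-3-ol
Product: 13 (2R,3S,4S,5S)-2,5-bis(4-hydroxy-3-methoxyphenyl)-3,4-dimethyloxolan-3-ol
Conditions: K2CO3, MeOH, rt; aqueous NH4Cl work-up
Reagents that add atoms: none
Why: base-mediated methanolysis (transesterification) of the two aryl pivalates, which should leave the oxolane, the tertiary alcohol and all four stereocentres untouched.

**Compound list**
1 | vanillin (4-hydroxy-3-methoxybenzaldehyde) | COc1cc(C=O)ccc1O | starting material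
2 | 4-formyl-2-methoxyphenyl pivalate | COc1cc(C=O)ccc1OC(=O)C(C)(C)C | intermediate
3 | rac-4-{hydroxy[dimethyl(phenyl)silyl]methyl}-2-methoxyphenyl pivalate | COc1cc(C(O)[Si](C)(C)c2ccccc2)ccc1OC(=O)C(C)(C)C | intermediate
4 | chlorosulfite ester of 3 (racemic, not isolated) | COc1cc(C(OS(=O)Cl)[Si](C)(C)c2ccccc2)ccc1OC(=O)C(C)(C)C | intermediate
5 | rac-4-{chloro[dimethyl(phenyl)silyl]methyl}-2-methoxyphenyl pivalate | COc1cc(C(Cl)[Si](C)(C)c2ccccc2)ccc1OC(=O)C(C)(C)C | intermediate
6 | (Z)-2-bromobut-2-ene | C/C=C(/C)Br | starting material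
7 | 4-{(1R,2Z)-1-[dimethyl(phenyl)silyl]-2-methylbut-2-en-1-yl}-2-methoxyphenyl pivalate | C/C=C(/C)[C@H](c1ccc(OC(=O)C(C)(C)C)c(OC)c1)[Si](C)(C)c1ccccc1 | intermediate
8 | open-chain zwitterion after C–C bond formation: BF3-alkoxide on the ring A carbinol carbon, tertiary cation β to silicon, configurations as carried into 10 (not isolated) | COc1cc([C@@H](O[B-](F)(F)F)[C@H](C)[C+](C)[C@H](c2ccc(OC(=O)C(C)(C)C)c(OC)c2)[Si](C)(C)c2ccccc2)ccc1OC(=O)C(C)(C)C | intermediate
9 | zwitterion after 1,2-silyl shift: silicon on the future C3, cation on the ring B benzylic carbon, configurations as in 10 (not isolated) | COc1cc([C@@H](O[B-](F)(F)F)[C@H](C)[C@](C)([Si](C)(C)c2ccccc2)[CH+]c2ccc(OC(=O)C(C)(C)C)c(OC)c2)ccc1OC(=O)C(C)(C)C | intermediate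
10 | (2R,3S,4S,5S)-3-[dimethyl(phenyl)silyl]-3,4-dimethyl-2,5-bis(3-methoxy-4-pivaloyloxyphenyl)oxolane | COc1cc([C@H]2O[C@H](c3ccc(OC(=O)C(C)(C)C)c(OC)c3)[C@@](C)([Si](C)(C)c4ccccc4)[C@H]2C)ccc1OC(=O)C(C)(C)C | intermediate
11 | (2R,3S,4S,5S)-3-(fluorodimethylsilyl)-3,4-dimethyl-2,5-bis(3-methoxy-4-pivaloyloxyphenyl)oxolane (not isolated) | COc1cc([C@H]2O[C@H](c3ccc(OC(=O)C(C)(C)C)c(OC)c3)[C@@](C)([Si](C)(C)F)[C@H]2C)ccc1OC(=O)C(C)(C)C | intermediate
12 | (2R,3S,4S,5S)-3,4-dimethyl-2,5-bis(3-methoxy-4-pivaloyloxyphenyl)oxolan-3-ol | COc1cc([C@H]2O[C@H](c3ccc(OC(=O)C(C)(C)C)c(OC)c3)[C@@](C)(O)[C@H]2C)ccc1OC(=O)C(C)(C)C | intermediate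
13 | (2R,3S,4S,5S)-2,5-bis(4-hydroxy-3-methoxyphenyl)-3,4-dimethyloxolan-3-ol | COc1cc([C@H]2O[C@H](c3ccc(O)c(OC)c3)[C@@](C)(O)[C@H]2C)ccc1O | target

**Step count and risks**
Total steps: 7. Longest linear sequence: 7 (1 → 2 → 3 → 5 → 7 → 10 → 12 → 13; compound 2 is used twice).

Most likely to fail, step 5: the β-silyl cation may lose silicon before the 1,2-shift (allylation instead of annulation), and the aldehyde-face topicity of a Z-configured silane may be incomplete. The fallback accepts the allylation and builds the C–O bonds afterwards. It sets out from 7 and 2: TiCl4 in CH2Cl2 at −78 °C should give, by anti Hosomi–Sakurai allylation, (1S,2R,3E)-2,3-dimethyl-1,4-bis(3-methoxy-4-pivaloyloxyphenyl)but-3-en-1-ol F1. Shi epoxidation of its E-trisubstituted styrene (KHSO5 as Oxone, buffered MeCN/water, 0 °C), using the ketone antipode from the L-fructose series so that reagent control delivers the (S,S)-oxirane, should give (1S,2S)-1-(3-methoxy-4-pivaloyloxyphenyl)-2-[(2S,3S)-3-(3-methoxy-4-pivaloyloxyphenyl)-2-methyloxiran-2-yl]propan-1-ol F2. Catalytic camphorsulfonic acid in CH2Cl2 should then open the epoxide at its benzylic carbon with inversion by the secondary hydroxyl (5-endo), and the route is rejoined at 12.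

Step 4: oxidative addition and reductive elimination at the α-methyl-substituted Z-alkenyl bromide may be slow, with erosion of enantioselectivity or Z-to-E isomerisation at nickel. The fallback makes the C–Si bond instead of the C–C bond and sets out from 2. Wittig reaction with 2-(triphenylphosphoranylidene)propanal (toluene, 80 °C) should give 4-[(1E)-2-methyl-3-oxoprop-1-en-1-yl]-2-methoxyphenyl pivalate F3, and methylenation with Ph3P=CH2 (THF, 0 °C) should give 4-[(1E)-2-methylbuta-1,3-dien-1-yl]-2-methoxyphenyl pivalate F4. Palladium-catalysed asymmetric 1,4-hydrosilylation with HSiCl2Ph ([PdCl(C3H5)]2 with a chiral monodentate binaphthyl phosphine of the MOP family) should give 4-{(1R,2Z)-1-[dichloro(phenyl)silyl]-2-methylbut-2-en-1-yl}-2-methoxyphenyl pivalate F5, the Z geometry following from cis 1,4-addition through the s-cis diene. Excess MeMgBr in THF then replaces both chlorides (the pivalate is lost here and is put back with PivCl in the same flask), and the route is rejoined at 7. The enantiomeric purity from this method is expected to be moderate and would have to be raised by crystallisation at the stage of 12.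

Step 6: the acid needed to cleave the phenyl–silicon bond may ionise the β-silyl benzylic ether (ring opening with loss of silicon), and migration of the tertiary carbon may be slow. The fallback activates silicon with nucleophiles instead of attacking the phenyl ring with an electrophile, so no acid is present. It sets out from 10: KH, t-BuOOH and Bu4NF in NMP at 70 °C should oxidise the hindered phenylsilane directly and cleave both pivalates in the same pot, and the route is rejoined at 13 with no new compound (F0).

**Further compounds**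
F1 | step 5 | (1S,2R,3E)-2,3-dimethyl-1,4-bis(3-methoxy-4-pivaloyloxyphenyl)but-3-en-1-ol | COc1cc([C@@H](O)[C@H](C)/C(C)=C/c2ccc(OC(=O)C(C)(C)C)c(OC)c2)ccc1OC(=O)C(C)(C)C
F2 | step 5 | (1S,2S)-1-(3-methoxy-4-pivaloyloxyphenyl)-2-[(2S,3S)-3-(3-methoxy-4-pivaloyloxyphenyl)-2-methyloxiran-2-yl]propan-1-ol | COc1cc([C@@H](O)[C@H](C)[C@]2(C)O[C@H]2c3ccc(OC(=O)C(C)(C)C)c(OC)c3)ccc1OC(=O)C(C)(C)C
F3 | step 4 | 4-[(1E)-2-methyl-3-oxoprop-1-en-1-yl]-2-methoxyphenyl pivalate | O=C/C(C)=C/c1ccc(OC(=O)C(C)(C)C)c(OC)c1
F4 | step 4 | 4-[(1E)-2-methylbuta-1,3-dien-1-yl]-2-methoxyphenyl pivalate | C=C/C(C)=C/c1ccc(OC(=O)C(C)(C)C)c(OC)c1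
F5 | step 4 | 4-{(1R,2Z)-1-[dichloro(phenyl)silyl]-2-methylbut-2-en-1-yl}-2-methoxyphenyl pivalate | C/C=C(/C)[C@H](c1ccc(OC(=O)C(C)(C)C)c(OC)c1)[Si](Cl)(Cl)c1ccccc1
F0 | step 6 | none | none
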